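## Structural features

Daucane numbering is used. C1 (quaternary, methyl C15), C2, C3, C4 (OH and isopropyl C11-C13) and C5 (H) form the five-membered ring. C1, C10 (O-isovaleryl), C9=C8 (methyl C14), C7, C6 (O-aroyl) and C5 form the seven-membered ring. β is the face of C15.

The rings are trans-fused (C15 β, H5 α). The five stereocentres C4, C5, C6, C1 and C10 are contiguous: 4α-OH/4β-isopropyl, 6β-O and 10α-O, which is (1S,4S,5S,6R,10R).

On the cyclopentane, C15, C6 and the isopropyl group all stand on the β face. The trans fusion is therefore probably the less stable arrangement next to a C6 carbonyl and has to be set kinetically.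

The fragile elements are:
- the tertiary C4 alcohol, 1,3 to the C6 oxygen (retro-aldol or elimination at the ketone level);
- the allylic, neopentyl ester at C10;
- the C8=C9 bond, which is β,γ to C6;
- two different esters beside a free phenol.

The real difficulty is the quaternary C1, wedged between carbinol C10 and C5, so the C1-C10 bond is the hardest one, and it lies in a seven-membered ring.

The key step exploits the array C5-C6(O)-C7H2-C8=C9. Read with C6 as an enol, the seven-membered ring is a cyclohepta-1,4-diene (C5=C6, C8=C9) whose only sp3-sp3 bond is C1-C10. That is the retron of a cis-divinylcyclopropane (C6-C7-C8) Cope rearrangement. Oxygen on C6 and a replaceable oxygen on C8 allow the anionic version.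

A second feature supports this: C1-C6, C15 and C11-C13 are a p-menth-1-en-4-ol whose ring bond C1-C6 has been moved to C1-C5, with the carbinol carbon as C4.

In one sentence: a lithium cis-1,2-dialkenylcyclopropanolate, made in the flask from a cyclopentenyl acylsilane and a β-alkoxyenone enolate, ring-enlarges by strain-releasing anionic oxy-Cope rearrangement to the hydroazulene. This is not the olefin-metathesis or aldol closure that would be drawn first.

## Logic of the disconnections

**23 back to 17 (through 22, 21, 20, with 18).** The bonds cut are the phenol O-Si bond, the acyl-O bond at C10 and the acyl-O bond at C6. The esters are the most fragile groups and they differ from each other, so they go on last and one at a time. What remains is a triol with three differentiated oxygens: free at C6, masked at C10 and unreactive at C4. The forward steps must acylate the hindered 6β-OH first and must never break a C-O bond at C6 or C10.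

**17 back to 15 (through 16).** The bonds cut are C6-H and C5-H. Both hydrogens lie on the α face, so they can be traced to a C5=C6 enol ether. This removes two stereocentres and uncovers the 1,4-diene retron. The forward steps need a proton at C5 and a hydride at C6, both from the α face, under non-epimerising conditions.

**15 back to 14.** The bond cut is C8-C14. Exchanging the methyl group for an oxygen leaving group turns C8 into a former carbonyl carbon. The four-carbon partner then shrinks to a methyl ketone, and the cyclopropane carbon C8 gains the oxyanion that accelerates the key step. The forward step needs an enol sulfonate of defined position (C8=C9) and a coupling that spares a silyl enol ether.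

**14 back to 6 and 9 (through 13, 12, 11, 10): key disconnection.** The bonds cut are C1-C10 and C6-C7, with C6-C8 as a transient bond. Cutting here removes the seven-membered ring, the quaternary C1 and C10 in one operation. It splits the skeleton into a C10 unit with one stereocentre and an achiral C4 unit. The forward step needs 1,2-addition to a hindered carbonyl, a cis cyclopropanolate, bonding at the α face of C1 under control of C4, and survival of a β-alkoxy enolate until it is trapped.

**6 back to 4 (through 5).** The bond cut is C6-Si. Silicon serves only to convert the C6 carbonyl into a carbanion by migrating to oxygen. The precursor is a plain enal. The forward steps need 1,2-silylation and an oxidation that does not trigger silyl migration.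

**4 back to 1 (through 3, 2).** C1=C5 is cut and C1=C6 is reconnected. All ten carbons and the C4 stereocentre then coincide with 1. The forward steps need cleavage of one alkene and an aldol condensation in which C5 acts as the nucleophile without expelling the C4 oxygen.

**9 back to 7 and 8.** The bond cut is C10-O. Both pieces are catalogue compounds. The forward step must give the (E) enol ether, because this geometry becomes the C10 configuration.

## Other disconnections considered

Alternative 1: Cut C8=C9 (the first idea). The forward key step is ring-closing metathesis of diene A1 with the second-generation Grubbs catalyst. The cut removes no stereocentre. A1 still carries all five contiguous centres, including the quaternary C1 next to carbinol C10 and the crowded all-β array C15/C6/isopropyl, and each would have to be built separately on a cyclopentane. The closure itself joins a 1,1-disubstituted alkene to a vinyl group on a neopentyl carbinol, which is a slow combination. The chosen plan instead sets C1 and C10 while it closes the ring.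

Alternative 2: Cut C6-C7 and C9-C10. The forward key step is a (4+3) cycloaddition of the fused furan A2 with an oxyallyl cation, giving the oxygen-bridged ketone A3. There are three objections.
- The bridge forces the oxygens on C6 and C10 onto the same face, whereas the target has 6β and 10α. One C-O bond would have to be inverted at a hindered or neopentyl carbon.
- One bridging atom has to serve for two ester oxygens.
- The C1=C5 bond of A3 would need a net trans addition of methyl and hydrogen inside a bicycle that favours cis delivery.

Alternative 3: Cut C1-C10 and C7-C8. The forward key step is the neutral tandem cyclopropanation/Cope rearrangement of silyloxydiene A4 with the rhodium carbenoid of an unsubstituted vinyldiazoacetate, giving A5. This strain-release logic is the closest to the chosen plan.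
- The donor/acceptor carbenoid puts an ester on C8 where a methyl group is needed, which costs several redox steps.
- C10 arrives as CH2.
- Later oxidation at the neopentyl γ-position of an enoate has no handle for regio- or stereocontrol.

The anionic version delivers oxygen at C6, a replaceable oxygen at C8 and the C10 oxygen with defined configuration in one step.

Key step: step 7

Assumption: (R)-(-)-terpinen-4-ol (1) is used in enantiopure form; a commercial lot of lower enantiomeric purity would have to be upgraded first.

Assumption: 4-(tert-butyldimethylsilyloxy)benzoic acid (18) is taken as a catalogue compound.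

## Steps

Step 1
Reactants: 1 (R)-(-)-terpinen-4-ol
Product: 2 triethylsilyl ether of 1
Conditions: TESOTf, 2,6-lutidine, CH2Cl2, 0 °C to rt
Reagents that add atoms: triethylsilyl triflate, CC[Si](CC)(CC)OS(=O)(=O)C(F)(F)F
Why: Silyl triflate/lutidine silylation of a hindered tertiary alcohol; the alkene is inert and C4 is not touched, so the (R) centre of 1 is carried over. The ether blocks hemiketal formation and retro-aldol cleavage in the next two steps.

Step 2
Reactants: 2 triethylsilyl ether of 1
Product: 3 (3R)-6-oxo-3-(propan-2-yl)-3-(triethylsilyloxy)heptanal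
Conditions: O3, CH2Cl2, -78 °C; then Me2S, -78 °C to rt
Reagents that add atoms: ozone, [O-][O+]=O
Why: Ozonolysis with reductive work-up cleaves the only C=C bond (C1=C6 in target numbering) into the C1 methyl ketone and the C6 aldehyde. The silyl ether and C4 are unaffected at low temperature.

Step 3
Reactants: 3 (3R)-6-oxo-3-(propan-2-yl)-3-(triethylsilyloxy)heptanal
Product: 4 (5S)-2-methyl-5-(propan-2-yl)-5-(triethylsilyloxy)cyclopent-1-ene-1-carbaldehyde
Conditions: piperidine (0.2 equiv), AcOH (0.2 equiv), 4 Å MS, toluene, 60 °C
Reagents that add atoms: none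
Why: Intramolecular aldol condensation through the aldehyde enamine (5-enolexo-exo-trig): C5 attacks the C1 ketone and loss of water gives the tetrasubstituted C1=C5 enal, the course known for 6-oxoheptanals obtained from 1-methylcyclohexenes. Secondary-amine catalysis selects the aldehyde as nucleophile, and the fully substituted C4 favours closure. The buffered medium and the weakly basic silyl ether oxygen should hold back β-elimination, as in the analogous closures of β-alkoxy dialdehydes.

Step 4
Reactants: 4 (5S)-2-methyl-5-(propan-2-yl)-5-(triethylsilyloxy)cyclopent-1-ene-1-carbaldehyde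
Product: 5 α-(dimethylphenylsilyl) carbinol of 4 (both C6 epimers)
Conditions: PhMe2SiLi, THF, -78 °C; sat. aq NH4Cl at -78 °C
Reagents that add atoms: dimethylphenylsilyllithium, [Li][Si](C)(C)c1ccccc1
Why: 1,2-Addition of a silyllithium to an aldehyde; conjugate addition is shut off by the fully substituted C1. The new carbinol centre is removed in step 5, and the cold quench prevents Brook rearrangement of the allylic α-silyl alkoxide.

Step 5
Reactants: 5 α-(dimethylphenylsilyl) carbinol of 4
Product: 6 [dimethyl(phenyl)silyl][(5S)-2-methyl-5-(propan-2-yl)-5-(triethylsilyloxy)cyclopent-1-en-1-yl]methanone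
Conditions: (COCl)2, DMSO, CH2Cl2, -78 °C; Et3N, -78 to 0 °C
Reagents that add atoms: none
Why: Swern oxidation is the standard way from α-hydroxysilanes to acylsilanes. The cold, non-acidic conditions avoid silyl migration and protodesilylation.

Step 6
Reactants: 7 but-3-yn-2-one; 8 4-methoxybenzyl alcohol
Product: 9 (E)-4-[(4-methoxybenzyl)oxy]but-3-en-2-one
Conditions: DABCO (10 mol %), CH2Cl2, 0 °C to rt
Reagents that add atoms: none
Why: Amine-catalysed oxa-Michael addition of an alcohol to an ynone. Protonation of the allenolate and equilibration give the (E)-β-alkoxyenone, the geometry that later fixes C10.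

Step 7
Reactants: 6 cyclopentenyl acylsilane; 9 (E)-4-[(4-methoxybenzyl)oxy]but-3-en-2-one
Product: 14 8-(trifluoromethylsulfonyloxy)-6-[dimethyl(phenyl)silyloxy]-10α-(4-methoxybenzyloxy)-4α-(triethylsilyloxy)-14-nordauca-5,8-diene, via lithium enolate 10 (not isolated), via alkoxide adduct 11 (not isolated), via cis-dialkenylcyclopropanolate 12 (not isolated), via cycloheptadienolate 13 (not isolated)
Conditions: 9, LDA, THF, -78 °C; add to 6, THF, -78 to -30 °C; Comins reagent, -78 to -20 °C; aq NH4Cl
Reagents that add atoms: N-(5-chloropyridin-2-yl)bis(trifluoromethanesulfonyl)imide (Comins reagent), FC(F)(F)S(=O)(=O)N(c1ccc(Cl)cn1)S(=O)(=O)C(F)(F)F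
Why: Kinetic lithium enolate 10 adds 1,2 to the acylsilane carbonyl of 6 (1,4-addition is shut off by the fully substituted C1) to give 11, whose 1,2-Brook shift moves silicon from C6 to oxygen while the emerging C6 allyl carbanion closes on the C8 carbonyl (3-exo-trig) to the lithium cis-1,2-dialkenylcyclopropanolate 12. Release of the three-membered-ring strain and the oxyanion on C8 then drive a Cope rearrangement at low temperature that breaks C6-C8, forms C1-C10 and leaves the C5=C6 silyl enol ether and the regiodefined C8=C9 enolate 13, which is fixed as triflate 14 before it can equilibrate. The closest known reaction type is the Brook rearrangement-mediated [3+4] annulation of alkenyl (also cycloalkenyl) acylsilanes with lithium enolates of alkenyl methyl ketones, and enolate triflation is standard. The seven-membered ring is closed not end to end but by [3,3] ring enlargement of the cyclopropane through the boat transition state that cis-divinylcyclopropanes require, with both arms folded over C7. In that boat the (E) geometry of C9=C10 and the ring-locked geometry of C5=C1 (C2 trans and C15 cis to C6) translate into O10 cis to C2 and trans to C15, so C1 and C10 are set together and stereospecifically. Their absolute sense is controlled by C4: C8 has to sit on one face of the cyclopentene, 1,3 to the C4 substituent on that face, and since the α face offers only the ether oxygen and the β face the branched C11, bonding at C1 should occur α, anti to isopropyl, while lithium bridging of O6 and O8 keeps the two arms cis and trans or mismatched cyclopropanolates can reopen to the carbanion and be funnelled through the lower boat. The step needs survival of the β-alkoxy enolate 13: because O10 derives from an (E) substituent, the C10-O bond starts near the nodal plane of the enolate, where E1cB loss of alkoxide is stereoelectronically poor, and the cold triflimide quench shortens the lifetime of 13.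

Step 8
Reactants: 14 enol triflate
Product: 15 6-[dimethyl(phenyl)silyloxy]-10α-(4-methoxybenzyloxy)-4α-(triethylsilyloxy)dauca-5,8-diene
Conditions: MeMgBr, Fe(acac)3 (5 mol %), THF/NMP, -30 to 0 °C
Reagents that add atoms: methylmagnesium bromide, C[Mg]Br
Why: Iron-catalysed Kumada-type coupling of an alkenyl triflate with a methyl Grignard reagent, fast at low temperature. It installs C14 with retention of the C8=C9 position and leaves the silyl ether, the silyl enol ether and the allylic ether untouched.

Step 9
Reactants: 15 dienyl silyl enol ether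
Product: 16 4α-hydroxy-10α-(4-methoxybenzyloxy)-5αH-dauc-8-en-6-one (trans-fused)
Conditions: HF·pyridine, pyridine, THF, -20 to 0 °C
Reagents that add atoms: none
Why: Fluoride-assisted cleavage of both silyl groups; the liberated C5=C6 enol ketonises by kinetic protonation at C5. The β face of C5 is closed by the syn pair C15 and C11, whereas the α face carries only O4 and the C10 methine, and O4 can relay the proton, so 5α-H (trans fusion) should result. The weakly acidic, cold medium disfavours C5 epimerisation, C7 enolisation (alkene conjugation) and retro-aldol cleavage.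

Step 10
Reactants: 16 β-hydroxy ketone
Product: 17 10α-(4-methoxybenzyloxy)-5αH-dauc-8-ene-4α,6β-diol
Conditions: Me4NBH(OAc)3, MeCN/AcOH, -30 °C
Reagents that add atoms: none
Why: Hydroxyl-directed Evans-Saksena reduction: the 4α-OH displaces acetate on boron and delivers hydride through a chair to the α face of the C6 carbonyl, giving the anti 1,3-diol, that is 6β-OH. External attack would come from the same face, because C15 and the isopropyl group shield the β face. The acidic medium does not enolise the ketone.

Step 11
Reactants: 17 4α,6β-diol; 18 4-(tert-butyldimethylsilyloxy)benzoic acid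
Product: 20 4α-hydroxy-10α-(4-methoxybenzyloxy)-5αH-dauc-8-en-6β-yl 4-(tert-butyldimethylsilyloxy)benzoate, via mixed anhydride 19 (not isolated)
Conditions: 18, 2,4,6-trichlorobenzoyl chloride, Et3N, THF, rt; then 17, DMAP, toluene, 40-60 °C
Reagents that add atoms: none
Why: Yamaguchi esterification: DMAP attacks 19 at the less hindered aroyl carbonyl and the acylpyridinium ion acylates the only secondary hydroxyl. The tertiary 4-OH is inert, O10 is masked, and C6 keeps its configuration because the C6-O bond is not broken.

Step 12
Reactants: 20 C6 ester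
Product: 21 4α,10α-dihydroxy-5αH-dauc-8-en-6β-yl 4-(tert-butyldimethylsilyloxy)benzoate
Conditions: DDQ, CH2Cl2/pH 7 buffer, 0 °C
Reagents that add atoms: none
Why: Oxidative cleavage of the 4-methoxybenzyl ether (benzylic hydride abstraction, then hydrolysis of the hemiacetal). The ester, the aryl silyl ether and the alkene are spared, and the C10-O bond stays intact.

Step 13
Reactants: 21 C10 alcohol
Product: 22 4α-hydroxy-10α-(3-methylbutanoyloxy)-5αH-dauc-8-en-6β-yl 4-(tert-butyldimethylsilyloxy)benzoate
Conditions: isovaleryl chloride, pyridine, DMAP (cat.), CH2Cl2, 0 °C to rt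
Reagents that add atoms: 3-methylbutanoyl chloride (isovaleryl chloride), CC(C)CC(=O)Cl
Why: Acylation of the secondary allylic alcohol through the acylpyridinium ion, with retention at C10. The tertiary 4-OH is too hindered to compete.

Step 14
Reactants: 22 silyl-protected diester
Product: 23 target, (1S,4S,5S,6R,10R)-4-hydroxy-6-(4-hydroxybenzoyloxy)dauc-8-en-10-yl 3-methylbutanoate
Conditions: TBAF, AcOH, THF, 0 °C
Reagents that add atoms: none
Why: Buffered fluoride cleaves the aryl silyl ether far faster than it attacks esters. Acetic acid protonates the phenoxide at once and so prevents acyl migration or ester cleavage.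

## Compound list

1 | (R)-(-)-terpinen-4-ol, (1R)-4-methyl-1-(propan-2-yl)cyclohex-3-en-1-ol | CC1=CC[C@@](O)(C(C)C)CC1 | starting material
2 | triethyl{[(1R)-4-methyl-1-(propan-2-yl)cyclohex-3-en-1-yl]oxy}silane | CC1=CC[C@@](O[Si](CC)(CC)CC)(C(C)C)CC1 | intermediate
3 | (3R)-6-oxo-3-(propan-2-yl)-3-(triethylsilyloxy)heptanal | CC(=O)CC[C@](O[Si](CC)(CC)CC)(C(C)C)CC=O | intermediate
4 | (5S)-2-methyl-5-(propan-2-yl)-5-(triethylsilyloxy)cyclopent-1-ene-1-carbaldehyde | CC1=C(C=O)[C@@](O[Si](CC)(CC)CC)(C(C)C)CC1 | intermediate
5 | [dimethyl(phenyl)silyl][(5S)-2-methyl-5-(propan-2-yl)-5-(triethylsilyloxy)cyclopent-1-en-1-yl]methanol, both carbinol epimers | CC1=C(C(O)[Si](C)(C)c2ccccc2)[C@@](O[Si](CC)(CC)CC)(C(C)C)CC1 | intermediate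
6 | [dimethyl(phenyl)silyl][(5S)-2-methyl-5-(propan-2-yl)-5-(triethylsilyloxy)cyclopent-1-en-1-yl]methanone | CC1=C(C(=O)[Si](C)(C)c2ccccc2)[C@@](O[Si](CC)(CC)CC)(C(C)C)CC1 | intermediate
7 | but-3-yn-2-one | CC(=O)C#C | starting material
8 | 4-methoxybenzyl alcohol | COc1ccc(CO)cc1 | starting material
9 | (E)-4-[(4-methoxybenzyl)oxy]but-3-en-2-one | CC(=O)/C=C/OCc1ccc(OC)cc1 | intermediate
10 | lithium (E)-4-[(4-methoxybenzyl)oxy]buta-1,3-dien-2-olate | [Li+].C=C([O-])/C=C/OCc1ccc(OC)cc1 | intermediate
11 | lithium alkoxide from 1,2-addition of 10 to 6 (C6 configuration of no consequence) | [Li+].CC1=C(C([O-])(CC(=O)/C=C/OCc2ccc(OC)cc2)[Si](C)(C)c2ccccc2)[C@@](O[Si](CC)(CC)CC)(C(C)C)CC1 | intermediate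
12 | lithium cis-1,2-dialkenylcyclopropanolate (C6 silyloxy and cyclopentenyl, C8 oxide and (E)-alkoxyvinyl, C8 on the α face of the cyclopentene) | [Li+].CC1=C([C@]2(O[Si](C)(C)c3ccccc3)C[C@]2([O-])/C=C/OCc4ccc(OC)cc4)[C@@](O[Si](CC)(CC)CC)(C(C)C)CC1 | intermediate
13 | lithium 6-[dimethyl(phenyl)silyloxy]-10α-(4-methoxybenzyloxy)-4α-(triethylsilyloxy)-14-nordauca-5,8-dien-8-olate | [Li+].[O-]C1=C[C@@H](OCc3ccc(OC)cc3)[C@@]2(C)CC[C@](O[Si](CC)(CC)CC)(C(C)C)C2=C(O[Si](C)(C)c2ccccc2)C1 | intermediate
14 | 8-(trifluoromethylsulfonyloxy)-6-[dimethyl(phenyl)silyloxy]-10α-(4-methoxybenzyloxy)-4α-(triethylsilyloxy)-14-nordauca-5,8-diene | FC(F)(F)S(=O)(=O)OC1=C[C@@H](OCc3ccc(OC)cc3)[C@@]2(C)CC[C@](O[Si](CC)(CC)CC)(C(C)C)C2=C(O[Si](C)(C)c2ccccc2)C1 | intermediate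
15 | 6-[dimethyl(phenyl)silyloxy]-10α-(4-methoxybenzyloxy)-4α-(triethylsilyloxy)dauca-5,8-diene | CC1=C[C@@H](OCc3ccc(OC)cc3)[C@@]2(C)CC[C@](O[Si](CC)(CC)CC)(C(C)C)C2=C(O[Si](C)(C)c2ccccc2)C1 | intermediate
16 | 4α-hydroxy-10α-(4-methoxybenzyloxy)-5αH-dauc-8-en-6-one | CC1=C[C@@H](OCc3ccc(OC)cc3)[C@@]2(C)CC[C@](O)(C(C)C)[C@@H]2C(=O)C1 | intermediate
17 | 10α-(4-methoxybenzyloxy)-5αH-dauc-8-ene-4α,6β-diol | CC1=C[C@@H](OCc3ccc(OC)cc3)[C@@]2(C)CC[C@](O)(C(C)C)[C@@H]2[C@H](O)C1 | intermediate
18 | 4-(tert-butyldimethylsilyloxy)benzoic acid | CC(C)(C)[Si](C)(C)Oc1ccc(cc1)C(=O)O | starting material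
19 | 4-(tert-butyldimethylsilyloxy)benzoic 2,4,6-trichlorobenzoic anhydride | CC(C)(C)[Si](C)(C)Oc1ccc(cc1)C(=O)OC(=O)c1c(Cl)cc(Cl)cc1Cl | intermediate
20 | 4α-hydroxy-10α-(4-methoxybenzyloxy)-5αH-dauc-8-en-6β-yl 4-(tert-butyldimethylsilyloxy)benzoate | CC1=C[C@@H](OCc3ccc(OC)cc3)[C@@]2(C)CC[C@](O)(C(C)C)[C@@H]2[C@H](OC(=O)c2ccc(O[Si](C)(C)C(C)(C)C)cc2)C1 | intermediate
21 | 4α,10α-dihydroxy-5αH-dauc-8-en-6β-yl 4-(tert-butyldimethylsilyloxy)benzoate | CC1=C[C@@H](O)[C@@]2(C)CC[C@](O)(C(C)C)[C@@H]2[C@H](OC(=O)c2ccc(O[Si](C)(C)C(C)(C)C)cc2)C1 | intermediate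
22 | 4α-hydroxy-10α-(3-methylbutanoyloxy)-5αH-dauc-8-en-6β-yl 4-(tert-butyldimethylsilyloxy)benzoate | CC1=C[C@@H](OC(=O)CC(C)C)[C@@]2(C)CC[C@](O)(C(C)C)[C@@H]2[C@H](OC(=O)c2ccc(O[Si](C)(C)C(C)(C)C)cc2)C1 | intermediate
23 | (1S,4S,5S,6R,10R)-4-hydroxy-6-(4-hydroxybenzoyloxy)dauc-8-en-10-yl 3-methylbutanoate (CNP0086724.4) | CC1=C[C@@H](OC(=O)CC(C)C)[C@@]2(C)CC[C@](O)(C(C)C)[C@@H]2[C@H](OC(=O)c2ccc(O)cc2)C1 | target

## Step count and least certain steps

There are 14 steps in total. The longest linear sequence has 13 steps (steps 1-5 and 7-14).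

**Step 7 (key step).** Three things are most likely to go wrong.
- Addition of the enolate to the hindered, twisted acylsilane carbonyl may be slow, so that proton transfer or self-condensation of the enolate takes over.
- 13 may lose 4-methoxybenzyl oxide by E1cB before it is triflated, especially if the rearrangement needs warming.
- The facial bias of C4 may be too weak, which would give bonding at C1 from both faces.

The fallback replaces the anionic annulation by a neutral, stepwise silyloxy-divinylcyclopropane. It sets out from 4 and comes back at 16.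

MeMgBr adds to 4 to give the carbinol F1. Dess-Martin periodinane gives the methyl ketone F2, and TBSOTf/Et3N gives the 2-silyloxydiene F3. Ethyl 2-diazopropanoate with Rh2(O2CCPh3)4 at -78 °C cyclopropanates the terminal enol ether double bond to the donor-acceptor cyclopropane ester F4. iBu2AlH at -78 °C gives the cyclopropanecarbaldehyde F5. The ylide from (4-methoxybenzyloxymethyl)triphenylphosphonium chloride and KHMDS gives the dialkenylcyclopropane F6. Only its (E) enol ether should rearrange on moderate heating in toluene, to the silyl enol ether F7, and HF·pyridine converts F7 into 16.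

**Step 9.** Four things are most likely to go wrong.
- The facial selectivity of the C5 protonation may be poor.
- The ketone may epimerise afterwards to the probably more stable cis-fused isomer.
- C7 may enolise, with migration of C8=C9 into conjugation.
- The C4-C5 bond may cleave by retro-aldol reaction.

The fallback sets C5 by a tethered syn addition instead of a protonation. It sets out from 15 and comes back at 16.

MeLi at -78 °C followed by the Comins reagent gives the C6 enol triflate F8. Pd(OAc)2/PPh3 with HCO2H/Et3N reduces it to the C5=C6 alkene F9, and TBAF frees the tertiary alcohol F10. Me2SiHCl/Et3N gives the hydrosilyl ether F11. Pt2[(CH2=CHSiMe2)2O]3 effects 5-endo intramolecular hydrosilylation on the α face to the oxasilolane F12 (5α-H, 6α-Si). Tamao oxidation (H2O2, KF, KHCO3) gives the 4α,6α-diol F13. Dess-Martin periodinane oxidises only the secondary alcohol, giving 16, which is reduced at once as in step 10.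

**Step 3.** The enamine may expel triethylsilanolate from C4 (β-elimination to an acyclic enal, with loss of the only stereocentre). The competing aldol regiochemistry, ketone enolate on aldehyde, is the second risk.

The fallback never places a carbanion or enamine at C5 while C6 is a carbonyl carbon. It sets out from 2 and comes back at 4.

Allylic oxidation (CrO3, 3,5-dimethylpyrazole) gives the enone F14, and H2O2/NaOH gives the epoxy ketone F15. Eschenmoser-Tanabe fragmentation (TsNHNH2, AcOH/CH2Cl2) gives the alkynyl ketone F16. SmI2/HMPA/t-BuOH closes C1-C5 by ketyl-alkyne 5-exo-dig cyclisation to the methylenecyclopentanol F17. Pyridinium chlorochromate effects the Babler-Dauben oxidative transposition to 4.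

**Step 11.** Acylation of the 6β-hydroxyl may be sluggish, because it lies on the face of C15 and the isopropyl group. Forcing conditions risk loss of the aryl silyl ether or elimination.

The fallback brings the aroyl group in intramolecularly. It sets out from 16 and comes back at 20.

An Evans-Tishchenko reaction of 16 with 4-(tert-butyldimethylsilyloxy)benzaldehyde and catalytic SmI2 reduces C6 from the α face and leaves the aroyl group on O4, as the tertiary ester F18. DBU then induces 1,3-acyl migration from the tertiary to the secondary oxygen, giving 20.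

## Further compounds

F1 | step 7 | 1-[(5S)-2-methyl-5-(propan-2-yl)-5-(triethylsilyloxy)cyclopent-1-en-1-yl]ethanol, both carbinol epimers | CC(O)C1=C(C)CC[C@]1(O[Si](CC)(CC)CC)C(C)C
F2 | step 7 | 1-[(5S)-2-methyl-5-(propan-2-yl)-5-(triethylsilyloxy)cyclopent-1-en-1-yl]ethanone | CC(=O)C1=C(C)CC[C@]1(O[Si](CC)(CC)CC)C(C)C
F3 | step 7 | tert-butyldimethylsilyl enol ether of F2 (2-silyloxydiene) | C=C(O[Si](C)(C)C(C)(C)C)C1=C(C)CC[C@]1(O[Si](CC)(CC)CC)C(C)C
F4 | step 7 | ethyl 2-(tert-butyldimethylsilyloxy)-1-methyl-2-(cyclopentenyl)cyclopropanecarboxylate, ester cis to cyclopentenyl, C8 on the α face | CC1=C([C@]2(O[Si](C)(C)C(C)(C)C)C[C@]2(C)C(=O)OCC)[C@@](O[Si](CC)(CC)CC)(C(C)C)CC1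
F5 | step 7 | corresponding cyclopropanecarbaldehyde | CC1=C([C@]2(O[Si](C)(C)C(C)(C)C)C[C@]2(C)C=O)[C@@](O[Si](CC)(CC)CC)(C(C)C)CC1
F6 | step 7 | cis-dialkenylcyclopropane with (E)-2-(4-methoxybenzyloxy)vinyl arm | CC1=C([C@]2(O[Si](C)(C)C(C)(C)C)C[C@]2(C)/C=C/OCc3ccc(OC)cc3)[C@@](O[Si](CC)(CC)CC)(C(C)C)CC1
F7 | step 7 | 6-(tert-butyldimethylsilyloxy)-10α-(4-methoxybenzyloxy)-4α-(triethylsilyloxy)dauca-5,8-diene | CC1=C[C@@H](OCc3ccc(OC)cc3)[C@@]2(C)CC[C@](O[Si](CC)(CC)CC)(C(C)C)C2=C(O[Si](C)(C)C(C)(C)C)C1
F8 | step 9 | 10α-(4-methoxybenzyloxy)-4α-(triethylsilyloxy)dauca-5,8-dien-6-yl triflate | CC1=C[C@@H](OCc3ccc(OC)cc3)[C@@]2(C)CC[C@](O[Si](CC)(CC)CC)(C(C)C)C2=C(OS(=O)(=O)C(F)(F)F)C1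
F9 | step 9 | 10α-(4-methoxybenzyloxy)-4α-(triethylsilyloxy)dauca-5,8-diene | CC1=C[C@@H](OCc3ccc(OC)cc3)[C@@]2(C)CC[C@](O[Si](CC)(CC)CC)(C(C)C)C2=CC1
F10 | step 9 | 10α-(4-methoxybenzyloxy)dauca-5,8-dien-4α-ol | CC1=C[C@@H](OCc3ccc(OC)cc3)[C@@]2(C)CC[C@](O)(C(C)C)C2=CC1
F11 | step 9 | dimethylsilyl (Si-H) ether of F10 | CC1=C[C@@H](OCc3ccc(OC)cc3)[C@@]2(C)CC[C@](O[SiH](C)C)(C(C)C)C2=CC1
F12 | step 9 | 4α-O,6α-Si-bridged dimethyloxasilolane, 5α-H | CC1=C[C@@H](OCc3ccc(OC)cc3)[C@@]2(C)CC[C@](O[Si]4(C)C)(C(C)C)[C@@H]2[C@@H]4C1
F13 | step 9 | 10α-(4-methoxybenzyloxy)-5αH-dauc-8-ene-4α,6α-diol | CC1=C[C@@H](OCc3ccc(OC)cc3)[C@@]2(C)CC[C@](O)(C(C)C)[C@@H]2[C@@H](O)C1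
F14 | step 3 | (6S)-3-methyl-6-(propan-2-yl)-6-(triethylsilyloxy)cyclohex-2-en-1-one | CC1=CC(=O)[C@@](O[Si](CC)(CC)CC)(C(C)C)CC1
F15 | step 3 | 2,3-epoxide of F14 (epoxide configuration of no consequence) | CC12CC[C@](O[Si](CC)(CC)CC)(C(C)C)C(=O)C1O2
F16 | step 3 | 5-ethynyl-6-methyl-5-(triethylsilyloxy)heptan-2-one, C4 configuration of 2 retained | CC(=O)CC[C@](O[Si](CC)(CC)CC)(C(C)C)C#C
F17 | step 3 | 1-methyl-2-methylidene-3-(propan-2-yl)-3-(triethylsilyloxy)cyclopentan-1-ol (C1 configuration of no consequence) | CC1(O)CC[C@](O[Si](CC)(CC)CC)(C(C)C)C1=C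
F18 | step 11 | 6β-hydroxy-10α-(4-methoxybenzyloxy)-5αH-dauc-8-en-4α-yl 4-(tert-butyldimethylsilyloxy)benzoate | CC1=C[C@@H](OCc3ccc(OC)cc3)[C@@]2(C)CC[C@](OC(=O)c3ccc(O[Si](C)(C)C(C)(C)C)cc3)(C(C)C)[C@@H]2[C@H](O)C1
A1 | alternative 1 | metathesis diene, cyclopentane with 1-hydroxyallyl arm on C1 and 1-hydroxy-3-methylbut-3-enyl arm on C5 | C=C[C@@H](O)[C@@]1(C)CC[C@](O)(C(C)C)[C@@H]1[C@H](O)CC(C)=C
A2 | alternative 2 | 4-(propan-2-yl)-5,6-dihydro-4H-cyclopenta[c]furan-4-ol | CC(C)[C@@]1(O)CCc2cocc21
A3 | alternative 2 | C6,C10-oxygen-bridged 14,15-dinordauc-1(5)-en-8-one adduct, bridge on the α face | O=C1C[C@@H]2O[C@H](C1)C1=C2[C@@](O)(C(C)C)CC1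
A4 | alternative 3 | triisopropylsilyl enol ether of the methyl ketone derived from 4 (2-silyloxydiene) | C=C(O[Si](C(C)C)(C(C)C)C(C)C)C1=C(C)CC[C@]1(O[Si](CC)(CC)CC)C(C)C
A5 | alternative 3 | methyl 6-(triisopropylsilyloxy)-4α-(triethylsilyloxy)dauca-5,8-dien-14-oate | COC(=O)C1=CC[C@@]2(C)CC[C@](O[Si](CC)(CC)CC)(C(C)C)C2=C(O[Si](C(C)C)(C(C)C)C(C)C)C1
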